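## Retrosynthetic overview

1. Target ⇒ removal of four MOM ethers from a tetra-MOM biflavone; the aryl methyl ether stays. Unit A is the acacetin half (joined at C6), unit B the apigenin half (joined at C8).
2. Key disconnection: the C6(unit A)–C8(unit B) biaryl bond, made by a new 5-OH-directed ligand-coupling arylation of 7-O-MOM-acacetin with a flavon-8-yl lead triacetate.
3. The lead reagent ⇐ unit B 8-boronic acid ⇐ 8-pinacol boronate ⇐ 8-iodide ⇐ tri-O-MOM-apigenin ⇐ apigenin.
4. 7-O-MOM-acacetin ⇐ acacetin.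
5. No ring is built: both chromone cores are bought intact. Order: protect unit A, functionalise unit B at C8, join, deprotect.

Assumption 1: the target SMILES has no stereodescriptor (no stereocentre, biaryl axis unspecified), so the compound is made as drawn, racemic about the axis.
Assumption 2: acacetin and apigenin are taken as commercially available catalogue chemicals.

## Route

Step 1
Reactants: 1 acacetin (5,7-dihydroxy-2-(4-methoxyphenyl)-4H-chromen-4-one)
Product: 2 7-O-MOM-acacetin (5-hydroxy-7-(methoxymethoxy)-2-(4-methoxyphenyl)-4H-chromen-4-one)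
Conditions: MOMCl (1.1 equiv), K2CO3, DMF, 0 °C → rt
Reagents that add atoms: chloromethyl methyl ether (MOMCl), COCCl
Why: Williamson-type MOM etherification in which the acidic, unhindered 7-OH reacts while the 5-OH stays locked in its hydrogen bond to the C4 carbonyl, so only O7 is alkylated.

Step 2
Reactants: 3 apigenin (5,7-dihydroxy-2-(4-hydroxyphenyl)-4H-chromen-4-one)
Product: 4 tri-O-MOM-apigenin (5,7-bis(methoxymethoxy)-2-[4-(methoxymethoxy)phenyl]-4H-chromen-4-one)
Conditions: NaH (3.6 equiv), MOMCl (3.6 equiv), DMF, 0 °C → rt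
Reagents that add atoms: chloromethyl methyl ether (MOMCl), COCCl
Why: exhaustive Williamson etherification through the sodium phenoxides, NaH in DMF being strong enough to break the chelate of the 5-OH so that all three hydroxyls become MOM ethers.

Step 3
Reactants: 4 tri-O-MOM-apigenin
Product: 5 8-iodo-5,7-bis(methoxymethoxy)-2-[4-(methoxymethoxy)phenyl]-4H-chromen-4-one
Conditions: NIS (1.15 equiv), DMF, 40 °C, dark
Reagents that add atoms: N-iodosuccinimide (NIS), O=C1CCC(=O)N1I
Why: electrophilic aromatic iodination, which in 5,7-dialkoxyflavones goes to C8 of the phloroglucinol ring (ortho to O1 and the 7-alkoxy group, para to the 5-alkoxy group) rather than the more congested C6, under neutral conditions that spare the MOM ethers.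

Step 4
Reactants: 5 8-iodo tri-O-MOM-apigenin
Product: 6 5,7-bis(methoxymethoxy)-2-[4-(methoxymethoxy)phenyl]-8-(4,4,5,5-tetramethyl-1,3,2-dioxaborolan-2-yl)-4H-chromen-4-one
Conditions: B2pin2 (1.5 equiv), PdCl2(dppf) (5 mol %), KOAc (3 equiv), 1,4-dioxane, 90 °C
Reagents that add atoms: bis(pinacolato)diboron (B2pin2), CC1(C)OB(OC1(C)C)B1OC(C)(C)C(C)(C)O1
Why: Miyaura borylation, in which the aryl iodide adds oxidatively to zerovalent palladium, acetate-assisted transmetalation with B2pin2 follows and reductive elimination gives the aryl boronate.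

Step 5
Reactants: 6 unit B 8-pinacol boronate
Product: 7 {5,7-bis(methoxymethoxy)-2-[4-(methoxymethoxy)phenyl]-4-oxo-4H-chromen-8-yl}boronic acid
Conditions: NaIO4 (3 equiv), NH4OAc (3 equiv), acetone/H2O 1:1, rt
Reagents that add atoms: water, O
Why: oxidative pinacol-ester cleavage, in which periodate destroys the pinacol released by the hydrolysis equilibrium (glycol cleavage to acetone) and so drives it to the free boronic acid at near-neutral pH that the MOM ethers tolerate.

Step 6
Reactants: 7 unit B 8-boronic acid; 2 7-O-MOM-acacetin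
Product: 9 tetra-MOM biflavone 5-hydroxy-7-(methoxymethoxy)-2-(4-methoxyphenyl)-6-{5,7-bis(methoxymethoxy)-2-[4-(methoxymethoxy)phenyl]-4-oxo-4H-chromen-8-yl}-4H-chromen-4-one (racemic about the biaryl axis), via flavon-8-yl lead triacetate 8 (not isolated)
Conditions: Pb(OAc)4 (1.0 equiv), Hg(OAc)2 (10 mol %), CHCl3, 40 °C, 2 h; then 2 (0.8 equiv), pyridine (3 equiv), 60 °C, 16 h
Reagents that add atoms: none
Why: Proposed new method: the chelated 5-OH of 2 exchanges for acetate on the tetravalent lead of 8 (pyridine takes up the AcOH and occupies the site the C4 carbonyl would otherwise chelate), and the resulting aryl(aryloxy)lead diacetate undergoes ligand coupling in which C6, the only free carbon ortho to O5 and the most nucleophilic carbon of the phloroglucinol ring, bonds to the lead-bound C8 of unit B with reductive elimination of Pb(OAc)2, after which the 6-aryl-cyclohexadienone tautomerises back to the hydrogen-bonded 5-hydroxyflavone; the regiochemistry is thus fixed on unit B by the carbon–lead bond and on unit A by the oxygen–lead bond, a 2,6-dialkoxyaryl group is the best class of transferring group on lead, and ligand coupling tolerates four ortho substituents; the closest known reaction type is the Pinhey ortho-arylation of electron-rich phenols by aryllead triacetates made in situ by boron-to-lead exchange, not yet shown for a carbonyl-chelated 5-hydroxyflavone as the phenol or for a flavon-8-yl lead reagent; no stereocentre is formed and the new axis arises racemic.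

Step 7
Reactants: 9 tetra-MOM biflavone
Product: 10 target CNP0302154.0 (5,7-dihydroxy-6-[5,7-dihydroxy-2-(4-hydroxyphenyl)-4-oxo-4H-chromen-8-yl]-2-(4-methoxyphenyl)-4H-chromen-4-one)
Conditions: HCl (1.25 M in MeOH), THF, 40 °C
Reagents that add atoms: none
Why: acid-catalysed acetal solvolysis (transacetalisation to dimethoxymethane) removes all four MOM groups while the aryl methyl ether is inert, and the mild acid avoids the Wessely–Moser ring-opening isomerisation of the 8-aryl-5-hydroxyflavone half that hot hydrohalic acids would cause; no stereocentre is involved.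

## Compound list

1 | acacetin, 5,7-dihydroxy-2-(4-methoxyphenyl)-4H-chromen-4-one | COc1ccc(cc1)-c1cc(=O)c2c(O)cc(O)cc2o1 | starting material
2 | 7-O-MOM-acacetin, 5-hydroxy-7-(methoxymethoxy)-2-(4-methoxyphenyl)-4H-chromen-4-one | COc1ccc(cc1)-c1cc(=O)c2c(O)cc(OCOC)cc2o1 | intermediate
3 | apigenin, 5,7-dihydroxy-2-(4-hydroxyphenyl)-4H-chromen-4-one | Oc1ccc(cc1)-c1cc(=O)c2c(O)cc(O)cc2o1 | starting material
4 | tri-O-MOM-apigenin, 5,7-bis(methoxymethoxy)-2-[4-(methoxymethoxy)phenyl]-4H-chromen-4-one | COCOc1ccc(cc1)-c1cc(=O)c2c(OCOC)cc(OCOC)cc2o1 | intermediate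
5 | 8-iodo-5,7-bis(methoxymethoxy)-2-[4-(methoxymethoxy)phenyl]-4H-chromen-4-one | COCOc1ccc(cc1)-c1cc(=O)c2c(OCOC)cc(OCOC)c(I)c2o1 | intermediate
6 | 5,7-bis(methoxymethoxy)-2-[4-(methoxymethoxy)phenyl]-8-(4,4,5,5-tetramethyl-1,3,2-dioxaborolan-2-yl)-4H-chromen-4-one | COCOc1ccc(cc1)-c1cc(=O)c2c(OCOC)cc(OCOC)c(B3OC(C)(C)C(C)(C)O3)c2o1 | intermediate
7 | {5,7-bis(methoxymethoxy)-2-[4-(methoxymethoxy)phenyl]-4-oxo-4H-chromen-8-yl}boronic acid | COCOc1ccc(cc1)-c1cc(=O)c2c(OCOC)cc(OCOC)c(B(O)O)c2o1 | intermediate
8 | flavon-8-yl lead triacetate, {5,7-bis(methoxymethoxy)-2-[4-(methoxymethoxy)phenyl]-4-oxo-4H-chromen-8-yl}lead triacetate (formed in the flask, not isolated) | COCOc1ccc(cc1)-c1cc(=O)c2c(OCOC)cc(OCOC)c([Pb](OC(C)=O)(OC(C)=O)OC(C)=O)c2o1 | intermediate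
9 | tetra-MOM biflavone, 5-hydroxy-7-(methoxymethoxy)-2-(4-methoxyphenyl)-6-{5,7-bis(methoxymethoxy)-2-[4-(methoxymethoxy)phenyl]-4-oxo-4H-chromen-8-yl}-4H-chromen-4-one (racemic about the axis) | COc1ccc(cc1)-c1cc(=O)c2c(O)c(-c3c(OCOC)cc(OCOC)c4c(=O)cc(-c5ccc(OCOC)cc5)oc34)c(OCOC)cc2o1 | intermediate
10 | CNP0302154.0, 5,7-dihydroxy-6-[5,7-dihydroxy-2-(4-hydroxyphenyl)-4-oxo-4H-chromen-8-yl]-2-(4-methoxyphenyl)-4H-chromen-4-one | COc1ccc(-c2cc(=O)c3c(O)c(-c4c(O)cc(O)c5c(=O)cc(-c6ccc(O)cc6)oc45)c(O)cc3o2)cc1 | target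

## Step count and risk assessment

Total step count: 7. Longest linear sequence: 6 steps (apigenin 3 → 4 → 5 → 6 → 7 → 9 → 10); the acacetin branch is one step before the union.

Most likely to fail, step 6 (the new arylation). The hydrogen-bonded 5-OH may not exchange onto lead, ligand coupling may go to the acyl-bearing C4a (a dearomatised by-product), or 8 may simply be protonated back to 4. The fallback is known chemistry, a Suzuki–Miyaura union of a 6-iodoflavone with the flavone-8-boronate; it sets out from 2 and 6 and comes back to the route at 10. The free 5-OH of 2 directs iodination to C6 (benzyltrimethylammonium dichloroiodate, CaCO3, CH2Cl2/MeOH, rt) to give 5-hydroxy-6-iodo-7-(methoxymethoxy)-2-(4-methoxyphenyl)-4H-chromen-4-one F1. Capping the 5-OH (NaH, MOMCl, DMF) gives 6-iodo-5,7-bis(methoxymethoxy)-2-(4-methoxyphenyl)-4H-chromen-4-one F2. Coupling F2 with the pinacol boronate 6 (Pd(OAc)2, SPhos, K3PO4, toluene/H2O, 100 °C) gives 5,7-bis(methoxymethoxy)-2-(4-methoxyphenyl)-6-{5,7-bis(methoxymethoxy)-2-[4-(methoxymethoxy)phenyl]-4-oxo-4H-chromen-8-yl}-4H-chromen-4-one F3. HCl/MeOH as in step 7 then strips the five MOM groups of F3 to give 10.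

Second, step 5 (liberating the boronic acid). The di-ortho-alkoxy pinacol ester may hydrolyse slowly, and the free boronic acid may protodeboronate on isolation. The fallback swaps boron for tin; it sets out from 5 and comes back to the route at 8. Iodide 5 is stannylated with hexabutylditin (Pd(PPh3)4, toluene, 110 °C) to give 5,7-bis(methoxymethoxy)-2-[4-(methoxymethoxy)phenyl]-8-(tributylstannyl)-4H-chromen-4-one F4. Tin-to-lead exchange of F4 with Pb(OAc)4 (Hg(OAc)2 cat., CHCl3, rt) forms 8 in the flask, and step 6 then continues as written from the addition of 2 and pyridine.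

Third, step 3 (C8 iodination). NIS may be too weak an electrophile for a ring deactivated by the chromone carbonyl, and adding acid to force it would strip the labile 5-O-MOM group. The fallback changes the halogen handle and bypasses the iodide; it sets out from 4 and comes back to the route at 6. NBS in DMF (0 °C → rt), the best-documented C8 halogenation of 5,7-dialkoxyflavones, gives 8-bromo-5,7-bis(methoxymethoxy)-2-[4-(methoxymethoxy)phenyl]-4H-chromen-4-one F5. Miyaura borylation of this bromide with a more active catalyst (Pd(OAc)2, SPhos, B2pin2, KOAc, 1,4-dioxane, 100 °C) gives 6 directly.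

## Further compounds

F1 | step 6 | 5-hydroxy-6-iodo-7-(methoxymethoxy)-2-(4-methoxyphenyl)-4H-chromen-4-one | COc1ccc(cc1)-c1cc(=O)c2c(O)c(I)c(OCOC)cc2o1
F2 | step 6 | 6-iodo-5,7-bis(methoxymethoxy)-2-(4-methoxyphenyl)-4H-chromen-4-one | COc1ccc(cc1)-c1cc(=O)c2c(OCOC)c(I)c(OCOC)cc2o1
F3 | step 6 | 5,7-bis(methoxymethoxy)-2-(4-methoxyphenyl)-6-{5,7-bis(methoxymethoxy)-2-[4-(methoxymethoxy)phenyl]-4-oxo-4H-chromen-8-yl}-4H-chromen-4-one | COc1ccc(cc1)-c1cc(=O)c2c(OCOC)c(-c3c(OCOC)cc(OCOC)c4c(=O)cc(-c5ccc(OCOC)cc5)oc34)c(OCOC)cc2o1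
F4 | step 5 | 5,7-bis(methoxymethoxy)-2-[4-(methoxymethoxy)phenyl]-8-(tributylstannyl)-4H-chromen-4-one | COCOc1ccc(cc1)-c1cc(=O)c2c(OCOC)cc(OCOC)c([Sn](CCCC)(CCCC)CCCC)c2o1
F5 | step 3 | 8-bromo-5,7-bis(methoxymethoxy)-2-[4-(methoxymethoxy)phenyl]-4H-chromen-4-one | COCOc1ccc(cc1)-c1cc(=O)c2c(OCOC)cc(OCOC)c(Br)c2o1
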